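**Retrosynthetic overview**

- The target is cut into two molecules of 4-hydroxy-7,8-dimethoxy-1-methylquinolin-2(1H)-one and one C10 cross-conjugated dienal, (E)-5-methyl-2-(prop-1-en-2-yl)hex-2-enal, whose carbons carry the lavandulane branching found between the two quinolones: O–CH(aryl)–CH(CMe2)–CH(iBu).
- Enabling feature: in the dihydropyran ring of quinolone unit A (O–CH(aryl)–CH–CH(iBu)–C-3=C-4) the ring oxygen and C-3 are the two nucleophilic sites of one 4-hydroxyquinolin-2-one. The CH(iBu) carbon is the β-carbon and the O–CH–aryl carbon the carbonyl carbon of an enal (aldehyde oxidation level: one O, one aryl C). The O–CMe2 carbon of ring B is a protonated isopropenyl group on the α-carbon.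
- Key disconnections: C-3(A)–CH(iBu) by Michael addition and O(A)–CH(aryl) by hemiacetalisation in one amine-catalysed formal 3+3 annulation; then aryl(B)–CH by oxocarbenium capture and O(B)–CMe2 by hydroalkoxylation with a second molecule of the quinolone in the same flask.
- Ring order: pyridone ring of the quinolone first (Friedel–Crafts acylation), then pyran ring A and pyran ring B in the last step. The quinolone comes from 1-bromo-2,3-dimethoxybenzene; the dienal from 3-methylbutanal by Wittig reaction, bromination–elimination and Suzuki coupling.
- Stereochemistry: the CH(iBu) centre (S) is set by a chiral primary amine. The ring-fusion CH (S, CMe2 trans to isobutyl) and the O–CH–aryl centre (R, cis fusion) should follow under thermodynamic control.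

Key step: step 7

Remark: which face of the α-branched iminium ion the cinchona primary amine opens is an assumption; the quinine-derived amine is taken to give the (S)-configured isobutyl centre, and its quinidine-derived pseudoenantiomer would be used if the sense should be the opposite.

**Route**

Step 1
Reactants: 1 1-bromo-2,3-dimethoxybenzene
Product: 2 2,3-dimethoxy-N-methylaniline
Conditions: MeNH2 (2 M in THF, 3 equiv), Pd2(dba)3 (1 mol %), BrettPhos [2-(dicyclohexylphosphino)-3,6-dimethoxy-2',4',6'-triisopropylbiphenyl] (2.5 mol %), NaOtBu (1.4 equiv), 1,4-dioxane, 80 °C, sealed vessel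
Reagents that add atoms: methylamine, CN
Why: Buchwald–Hartwig amination, in which the bulky biaryl phosphine should allow clean monoarylation of methylamine and tolerate the ortho-methoxy group.

Step 2
Reactants: 2 2,3-dimethoxy-N-methylaniline
Product: 3 3-[(2,3-dimethoxyphenyl)(methyl)amino]-3-oxopropanoic acid
Conditions: Meldrum's acid (1.1 equiv), toluene, 100 °C
Reagents that add atoms: Meldrum's acid (2,2-dimethyl-1,3-dioxane-4,6-dione), CC1(C)OC(=O)CC(=O)O1
Why: N-acylation of the secondary aniline by ring opening of Meldrum's acid with loss of acetone should give the malonic acid monoamide without a coupling agent.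

Step 3
Reactants: 3 3-[(2,3-dimethoxyphenyl)(methyl)amino]-3-oxopropanoic acid
Product: 4 4-hydroxy-7,8-dimethoxy-1-methylquinolin-2(1H)-one
Conditions: P2O5 in MeSO3H (Eaton's reagent), 70 °C
Reagents that add atoms: none
Why: Intramolecular Friedel–Crafts acylation at the only free position ortho to nitrogen (para to the 3-methoxy group) followed by enolisation should give the 4-hydroxy-2-quinolone with the 7,8-dimethoxy pattern.

Step 4
Reactants: 5 3-methylbutanal
Product: 6 (E)-5-methylhex-2-enal
Conditions: Ph3P=CHCHO (0.5 equiv relative to 5), toluene, 80 °C
Reagents that add atoms: (triphenylphosphoranylidene)acetaldehyde, O=CC=P(c1ccccc1)(c1ccccc1)c1ccccc1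
Why: Wittig olefination with a stabilised ylide should give the (E)-enal, and the excess of the volatile aldehyde suppresses a second homologation.

Step 5
Reactants: 6 (E)-5-methylhex-2-enal
Product: 8 (Z)-2-bromo-5-methylhex-2-enal, via dibromide 7 (not isolated)
Conditions: Br2 (1.05 equiv), CH2Cl2, −10 °C; then Et3N (1.5 equiv), 0 °C to rt
Reagents that add atoms: bromine, BrBr
Why: Bromine addition to the enal and base-induced loss of HBr (removal of the acidic α-hydrogen, departure of the β-bromide) is the standard α-bromination of enals and should leave the formyl group trans to the alkyl chain.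

Step 6
Reactants: 8 (Z)-2-bromo-5-methylhex-2-enal
Product: 9 (E)-5-methyl-2-(prop-1-en-2-yl)hex-2-enal
Conditions: isopropenylboronic acid pinacol ester (1.3 equiv), Pd(PPh3)4 (3 mol %), K3PO4 (2 equiv), aqueous THF, 50 °C; the dienal is used promptly
Reagents that add atoms: 2-isopropenyl-4,4,5,5-tetramethyl-1,3,2-dioxaborolane, CC(=C)B1OC(C)(C)C(C)(C)O1
Why: Suzuki–Miyaura coupling of the activated alkenyl bromide should proceed with retention of the double-bond geometry and give the cross-conjugated dienal.

Step 7
Reactants: 4 4-hydroxy-7,8-dimethoxy-1-methylquinolin-2(1H)-one (first molecule, becomes quinolone unit A); 9 (E)-5-methyl-2-(prop-1-en-2-yl)hex-2-enal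
Product: 12 CNP0275598.1 (target), via lactol 10 (not isolated), via C-aryl dihydropyran 11 (not isolated)
Conditions: first stage: 4 (1.05 equiv), 9 (1.0 equiv), 9-amino-9-deoxy-epi-quinine [(8S,9S)-6'-methoxycinchonan-9-amine] (20 mol %), CF3CO2H (40 mol %), CHCl3, 25 °C; second stage in the same flask: a second portion of 4 (1.1 equiv), CF3SO3H (1.0 equiv), 0 °C to 40 °C
Reagents that add atoms: 4-hydroxy-7,8-dimethoxy-1-methylquinolin-2(1H)-one (second molecule of compound 4; becomes quinolone unit B), COc1ccc2c(O)cc(=O)n(C)c2c1OC
Why: Proposed new method: the primary amine should condense with 9 to a cross-conjugated iminium ion, C-3 of the first molecule of 4 adds to its β-carbon (the carbon that carries the isobutyl group) and, after hydrolysis, the 4-hydroxyl closes on the aldehyde carbon to lactol 10, so that the C–C and the C–O bond of pyran ring A arise in one catalytic cycle; CF3SO3H then ionises 10 to a cyclic oxocarbenium ion, C-3 of the second molecule of 4 captures it (11), and Markovnikov protonation of the isopropenyl group lets the new 4-hydroxyl close pyran ring B, so that two molecules of 4 and one of 9 give 12 and one molecule of water. The closest known reaction types are the amine-catalysed Michael addition/hemiacetalisation of 4-hydroxycoumarins and 4-hydroxyquinolin-2-ones with β-alkyl enals, primary-amine iminium catalysis of α-branched enals with carbon nucleophiles, the acid-mediated C-alkylation of 4-hydroxycoumarins by hemiacetals and benzylic alcohols, and the acid cyclisation of 3-prenyl-4-hydroxyquinolin-2-ones to 2,2-dimethyldihydropyrans; new are the α-isopropenyl enal as acceptor and the telescoping of the four bond formations. Ring A closes by an intermolecular conjugate addition followed by 6-exo-trig attack of oxygen on the carbonyl group (formal 3+3 annulation), ring B by an intermolecular Friedel–Crafts-type attack on the oxocarbenium ion followed by 6-exo-trig Markovnikov addition of the 4-hydroxyl to the protonated isopropenyl group. The isobutyl-bearing centre (S) is set by the catalyst, whose protonated quinuclidine guides the enol of 4 to one face of the iminium ion; the neighbouring ring-fusion centre is epimerisable (through the open aldehyde in the first stage, through reversible protonation in the second) and should settle with its branch trans to isobutyl, which avoids the gauche contact between isobutyl and the quaternary carbon; the O–CH–aryl centre follows from the cis ring fusion, the less strained junction of two pyran rings that are each fused to a planar quinolone, and can correct itself because the benzylic C–O bond ionises reversibly in acid. The step needs 1,4- instead of 1,2-addition to the iminium ion (favoured by the α-branch next to the iminium carbon and the unhindered β-CH), no racemic background addition in the acid stage (9 is the limiting component of the first stage and is consumed before the second portion of 4 is added), ring closure through O-4 and not through the lactam oxygen (the N-methyl-4-hydroxy-2-quinolone tautomer reacts as such), and attack of C-3 at the oxocarbenium carbon instead of the tertiary cation (steric).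

**Compound list**

1 | 1-bromo-2,3-dimethoxybenzene | COc1cccc(Br)c1OC | starting material
2 | 2,3-dimethoxy-N-methylaniline | CNc1cccc(OC)c1OC | intermediate
3 | 3-[(2,3-dimethoxyphenyl)(methyl)amino]-3-oxopropanoic acid | COc1cccc(N(C)C(=O)CC(=O)O)c1OC | intermediate
4 | 4-hydroxy-7,8-dimethoxy-1-methylquinolin-2(1H)-one | COc1ccc2c(O)cc(=O)n(C)c2c1OC | intermediate
5 | 3-methylbutanal | CC(C)CC=O | starting material
6 | (E)-5-methylhex-2-enal | CC(C)C/C=C/C=O | intermediate
7 | 2,3-dibromo-5-methylhexanal (mixture of stereoisomers, not isolated) | CC(C)CC(Br)C(Br)C=O | intermediate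
8 | (Z)-2-bromo-5-methylhex-2-enal | CC(C)C/C=C(\Br)C=O | intermediate
9 | (E)-5-methyl-2-(prop-1-en-2-yl)hex-2-enal | CC(C)C/C=C(/C=O)C(C)=C | intermediate
10 | (3R,4S)-2-hydroxy-7,8-dimethoxy-6-methyl-4-(2-methylpropyl)-3-(prop-1-en-2-yl)-3,4-dihydro-2H-pyrano[3,2-c]quinolin-5(6H)-one (both anomers at C-2, not isolated) | COc1ccc2c3c(c(=O)n(C)c2c1OC)[C@@H](CC(C)C)[C@H](C(C)=C)C(O)O3 | intermediate
11 | (2R,3R,4S)-2-(4-hydroxy-7,8-dimethoxy-1-methyl-2-oxo-1,2-dihydroquinolin-3-yl)-7,8-dimethoxy-6-methyl-4-(2-methylpropyl)-3-(prop-1-en-2-yl)-3,4-dihydro-2H-pyrano[3,2-c]quinolin-5(6H)-one (not isolated) | COc1ccc2c3c(c(=O)n(C)c2c1OC)[C@@H](CC(C)C)[C@H](C(C)=C)[C@@H](O3)c2c(O)c3ccc(OC)c(OC)c3n(C)c2=O | intermediate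
12 | CNP0275598.1: 7,8-dimethoxy-6-methyl-4-(2-methylpropyl)-3,4-dihydro-2H-pyrano[3,2-c]quinolin-5-one (unit A) whose C-2/C-3 bond is cis-fused to C-4/C-3 of a 7,8-dimethoxy-2,2,6-trimethyl-3,4-dihydro-2H-pyrano[3,2-c]quinolin-5-one (unit B); (R) at O–CH–aryl, (S) at the ring-fusion CH, (S) at CH–isobutyl | COc1ccc2c3c(c(=O)n(C)c2c1OC)[C@@H](CC(C)C)[C@H]1[C@@H](O3)c2c(c3ccc(OC)c(OC)c3n(C)c2=O)OC1(C)C | target

**Step count and risks**

Total step count: 7. Longest linear sequence: 4 steps (steps 1, 2, 3, 7 or steps 4, 5, 6, 7).

Steps most likely to fail:

Step 7. 1,2-Addition followed by oxa-electrocyclisation may outrun the conjugate addition. Facial selectivity on the α-branched iminium ion may be poor because of E/Z scrambling through the dienamine. Acid-induced ring opening in the second stage may erode the configuration at the isobutyl-bearing carbon or lead to another ring-fusion diastereomer. The fallback uses known chemistry, sets out from 4 and 5 and comes back at 12. Compound 4 is condensed with 3-methylbut-2-enal (ethylenediammonium diacetate, MeOH, 65 °C; Knoevenagel condensation/oxa-6π-electrocyclisation) to veprisine F1. Then 4, 5 and F1 are heated with ethylenediammonium diacetate in toluene at 110 °C in a sealed tube, so that 4 and 5 condense to 7,8-dimethoxy-1-methyl-3-(3-methylbutylidene)quinoline-2,4-dione F2 (not isolated). F2 should add as a 1-oxadiene to the pyran double bond of F1 in a hetero-Diels–Alder reaction with inverse electron demand (domino Knoevenagel/hetero-Diels–Alder reaction); the oxygen goes to the benzylic carbon and the cis alkene gives the cis ring fusion. The diastereomers are separated on silica, and the racemate is resolved by preparative HPLC on a chiral stationary phase, which parts 12 from its enantiomer ent-12 F3.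

Step 6. Base-induced self-condensation of the bromoenal, protodeboronation of the alkenylboronate or loss of the double-bond geometry may defeat the coupling. The fallback sets out from 5 and comes back at 9. Methyl 3-methylbut-2-enoate is deprotonated with LiN(iPr)2 (THF, −78 °C) and the dienolate is added through its α-carbon to 5 to give methyl 3-hydroxy-5-methyl-2-(prop-1-en-2-yl)hexanoate F4. Mesylation (MeSO2Cl, Et3N, CH2Cl2, 0 °C) gives the mesylate F5, and elimination with 1,8-diazabicyclo[5.4.0]undec-7-ene gives methyl (E)-5-methyl-2-(prop-1-en-2-yl)hex-2-enoate F6, purified from its geometric isomer by chromatography. Reduction with iBu2AlH (CH2Cl2, −78 °C) gives (E)-5-methyl-2-(prop-1-en-2-yl)hex-2-en-1-ol F7, and oxidation with MnO2 (CH2Cl2, rt) gives 9.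

Step 3. Decarboxylation of the malonamic acid before ring closure, or sulfonation and O-demethylation of the electron-rich ring in hot MeSO3H, may compete with the acylation. The fallback sets out from 2 and comes back at 4. Compound 2 is fused with bis(2,4,6-trichlorophenyl) malonate (neat, 220 °C); N-acylation and thermal ring closure of the activated aryl malonate should give 4 in one operation without strong acid, and no new compound is made on the way.

Further compounds
F1 | step 7 | veprisine, 7,8-dimethoxy-2,2,6-trimethyl-2H-pyrano[3,2-c]quinolin-5(6H)-one | COc1ccc2c3c(C=CC(C)(C)O3)c(=O)n(C)c2c1OC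
F2 | step 7 | 7,8-dimethoxy-1-methyl-3-(3-methylbutylidene)quinoline-2,4(1H,3H)-dione | COc1ccc2C(=O)C(=CCC(C)C)C(=O)N(C)c2c1OC
F3 | step 7 | ent-12, enantiomer of the target | COc1ccc2c3c(c(=O)n(C)c2c1OC)[C@H](CC(C)C)[C@@H]1[C@H](O3)c2c(c3ccc(OC)c(OC)c3n(C)c2=O)OC1(C)C
F4 | step 6 | methyl 3-hydroxy-5-methyl-2-(prop-1-en-2-yl)hexanoate (mixture of diastereomers) | COC(=O)C(C(C)=C)C(O)CC(C)C
F5 | step 6 | methyl 5-methyl-3-(methylsulfonyloxy)-2-(prop-1-en-2-yl)hexanoate | COC(=O)C(C(C)=C)C(OS(C)(=O)=O)CC(C)C
F6 | step 6 | methyl (E)-5-methyl-2-(prop-1-en-2-yl)hex-2-enoate | COC(=O)/C(=C/CC(C)C)C(C)=C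
F7 | step 6 | (E)-5-methyl-2-(prop-1-en-2-yl)hex-2-en-1-ol | OC/C(=C/CC(C)C)C(C)=C
F0 | step 3 | none | none
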